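The unbranched C28 acyl chain is cut at C8–C9. Its C5–C8 methylenes are carried as the four ring carbons of a 2,5-disubstituted thiophene. The unsubstituted α-carbon C5 of that ring (future C8) can therefore act as a carbon nucleophile. In one operation, a Friedel–Crafts acylation joins this carbon to the carbonyl carbon of icosanoyl chloride (future C9). This lines up all 28 chain carbons with the phenethyl ester already in place. The precursor is 2-phenylethyl 4-(thiophen-2-yl)butanoate: ester C1, methylenes C2–C4 and a 2-thienyl ring with a free C5–H. Deoxygenation at C9 and reductive removal of sulfur then leave only methylenes.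

Key step: step 3

Assumption: the SMILES defines the alcohol part as 2-phenylethyl (O–CH2–CH2–Ph), so the target has no stereocentre and no stereogenic double bond. It is achiral, no enantiomer has to be selected, and no SMILES needs stereodescriptors. Chain numbers C1–C28 refer to the octacosanoyl chain (C1 = ester carbonyl). C1–C4 come from the thienylbutanoic acid side chain, C5–C8 from its ring and C9–C28 from arachidic acid (4 + 4 + 20 = 28).

Step 1
Reactants: 1 4-(thiophen-2-yl)butanoic acid; 2 2-phenylethanol
Product: 3 2-phenylethyl 4-(thiophen-2-yl)butanoate
Conditions: DCC, DMAP (cat.), CH2Cl2, 0 °C → rt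
Reagents that add atoms: none
Why: Steglich esterification (carbodiimide activation with DMAP acyl transfer) couples a primary alcohol under neutral conditions, so the acid never meets the strongly acidic or Lewis acidic activation under which its side chain could acylate thiophene C3 intramolecularly.

Step 2
Reactants: 4 icosanoic acid (arachidic acid)
Product: 5 icosanoyl chloride
Conditions: SOCl2, toluene, 70 °C; then evaporation with toluene, used without purification
Reagents that add atoms: thionyl chloride, O=S(Cl)Cl
Why: Acyl chloride formation through the acyl chlorosulfite is a standard activation of saturated fatty acids, gives only gaseous coproducts, and is run without DMF so that no chloroiminium salt able to formylate the thiophene is carried into step 3.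

Step 3
Reactants: 3 2-phenylethyl 4-(thiophen-2-yl)butanoate; 5 icosanoyl chloride
Product: 6 2-phenylethyl 4-(5-icosanoylthiophen-2-yl)butanoate
Conditions: SnCl4 (2 equiv) added to 3 + 5, CH2Cl2, 0 °C → rt; then ice/1 M HCl
Reagents that add atoms: none
Why: SnCl4 polarises 5 to an acylium-type electrophile that is attacked by the free α-carbon C5 of the thiophene in 3, and the sulfur-stabilised σ-complex rearomatises by loss of the C5 proton as HCl, which forms the future C8–C9 bond. The reaction type is the Friedel–Crafts acylation of 2-alkylthiophenes with fatty acyl chlorides, a well-established entry to long-chain acids. No ring is closed and no stereocentre is created. Site selectivity within the heterocycle (C5 over C3 and C4) follows from the better delocalisation of charge onto sulfur after α-attack, reinforced by the C2 alkyl group, which activates C5 and shields C3. Chemoselectivity over the phenyl ring of the ester follows from the far higher nucleophilicity of a thiophene α-position compared with a monoalkylbenzene, which this mild Lewis acid should leave untouched, and the new ketone deactivates the ring against a second acylation. Two equivalents of SnCl4 are used because the ester and the product ketone each bind Lewis acid, and SnCl4 is preferred to AlCl3 because it spares both the thiophene and the ester.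

Step 4
Reactants: 6 2-phenylethyl 4-(5-icosanoylthiophen-2-yl)butanoate
Product: 8 2-phenylethyl 4-(5-icosylthiophen-2-yl)butanoate, via thienyl carbinol 7 (not isolated)
Conditions: Et3SiH (2.5 equiv), TFA/CH2Cl2 1:1, 0 °C → rt
Reagents that add atoms: none
Why: In this ionic hydrogenation of an aryl ketone, protonation and hydride transfer from the silane give racemic carbinol 7, which ionises in TFA to a thiophene-stabilised carbocation that takes up a second hydride and so erases the transient stereocentre, while the primary alkyl ester and the phenyl ring are inert to TFA and silane and the limited silane charge at room temperature holds back the slower reduction of the ring.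

Step 5
Reactants: 8 2-phenylethyl 4-(5-icosylthiophen-2-yl)butanoate
Product: 9 2-phenylethyl octacosanoate (target)
Conditions: Raney Ni (W-2, washed neutral and solvent-exchanged, large excess), H2 (1 atm), THF, 55 °C; hot filtration through Celite
Reagents that add atoms: none
Why: Raney nickel reductive desulfurisation cleaves both C–S bonds of the 2,5-dialkylthiophene and saturates the released C4 unit to the C5–C8 tetramethylene, whereas the ester C–O bond is homobenzylic and thus not hydrogenolysed, the phenyl ring is not reduced at one atmosphere, and a neutral catalyst in an aprotic solvent excludes ester exchange.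

Compound list
1 | 4-(thiophen-2-yl)butanoic acid | OC(=O)CCCc1cccs1 | starting material
2 | 2-phenylethanol | OCCc1ccccc1 | starting material
3 | 2-phenylethyl 4-(thiophen-2-yl)butanoate | O=C(CCCc1cccs1)OCCc1ccccc1 | intermediate
4 | icosanoic acid (arachidic acid) | CCCCCCCCCCCCCCCCCCCC(=O)O | starting material
5 | icosanoyl chloride | CCCCCCCCCCCCCCCCCCCC(=O)Cl | intermediate
6 | 2-phenylethyl 4-(5-icosanoylthiophen-2-yl)butanoate | CCCCCCCCCCCCCCCCCCCC(=O)c1ccc(CCCC(=O)OCCc2ccccc2)s1 | intermediate
7 | 2-phenylethyl 4-[5-(1-hydroxyicosyl)thiophen-2-yl]butanoate (racemic, formed and consumed in the flask) | CCCCCCCCCCCCCCCCCCCC(O)c1ccc(CCCC(=O)OCCc2ccccc2)s1 | intermediate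
8 | 2-phenylethyl 4-(5-icosylthiophen-2-yl)butanoate | CCCCCCCCCCCCCCCCCCCCc1ccc(CCCC(=O)OCCc2ccccc2)s1 | intermediate
9 | 2-phenylethyl octacosanoate (achiral) | CCCCCCCCCCCCCCCCCCCCCCCCCCCC(=O)OCCc1ccccc1 | target

Total step count: 5. Longest linear sequence: 4 (steps 1, 3, 4, 5; step 2 runs in parallel).

Steps most likely to fail

1. Step 3 (key step).
- **Risk:** acid-induced oligomerisation of the electron-rich thiophene, stalling because the ester and the product ketone tie up the Lewis acid, or erosion of the α-selectivity.
- **Fallback:** cross-coupling replaces electrophilic substitution and forms the same C8–C9 bond. Setting out from 3, electrophilic bromination at thiophene C5 with NBS in DMF at 0 °C in the dark should give 2-phenylethyl 4-(5-bromothiophen-2-yl)butanoate F1. In a second flask, commercial icos-1-ene (C=CCCCCCCCCCCCCCCCCCC) is hydroborated with 9-BBN-H in THF to 9-icosyl-9-borabicyclo[3.3.1]nonane F2. A B-alkyl Suzuki–Miyaura coupling of the two [PdCl2(dppf), K3PO4, THF/DMF/H2O, 50 °C] should deliver 8 directly. The route is rejoined at 8 and step 4 is no longer needed.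

2. Step 4.
- **Risk:** spill-over of the ionic hydrogenation into the thiophene ring, which would blur the intermediate. Other risks are stalling at the carbinol or trifluoroacetate stage, and proton loss from the carbocation followed by cationic dimerisation.
- **Fallback:** sulfur-based deoxygenation merged with the last step. Setting out from 6, ethane-1,2-dithiol and BF3·OEt2 in CH2Cl2 should convert the ketone into 2-phenylethyl 4-[5-(2-nonadecyl-1,3-dithiolan-2-yl)thiophen-2-yl]butanoate F3. A Mozingo-type treatment with neutral Raney nickel in THF should then strip the two dithiolane sulfurs and the ring sulfur in one operation. The route is rejoined at 9.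

3. Step 5.
- **Risk:** incomplete hydrogenolysis or residual unsaturation on a hydrogen-depleted catalyst, retention of the waxy product on the nickel, loss of the phenethyl ester on an insufficiently neutral catalyst, or partial saturation of the phenyl ring.
- **Fallback:** sulfur is removed before the ester is installed. Setting out from 8, saponification with LiOH in THF/MeOH/H2O should give 4-(5-icosylthiophen-2-yl)butanoic acid F4. Its sodium salt is desulfurised with active Raney nickel in hot aqueous ethanol, where neither an ester nor a phenyl ring is at stake. This should give octacosanoic acid F5, which can be purified by recrystallisation. Steglich esterification with 2 (DCC, DMAP, warm CH2Cl2/toluene) rejoins the route at 9.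

Further compounds
F1 | step 3 | 2-phenylethyl 4-(5-bromothiophen-2-yl)butanoate | O=C(CCCc1ccc(Br)s1)OCCc1ccccc1
F2 | step 3 | 9-icosyl-9-borabicyclo[3.3.1]nonane | CCCCCCCCCCCCCCCCCCCCB1C2CCCC1CCC2
F3 | step 4 | 2-phenylethyl 4-[5-(2-nonadecyl-1,3-dithiolan-2-yl)thiophen-2-yl]butanoate | CCCCCCCCCCCCCCCCCCCC1(SCCS1)c1ccc(CCCC(=O)OCCc2ccccc2)s1
F4 | step 5 | 4-(5-icosylthiophen-2-yl)butanoic acid | CCCCCCCCCCCCCCCCCCCCc1ccc(CCCC(=O)O)s1
F5 | step 5 | octacosanoic acid | CCCCCCCCCCCCCCCCCCCCCCCCCCCC(=O)O
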